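A direct plan would make one orsellinate ring, methyl orsellinate A1, by a Michael–Dieckmann annulation of two acyclic esters and aromatisation through its dibromide A2, and would use A1 three times.
It would turn A1 into the 4-O-benzyl-2-O-methyl acid chloride A3 (ring B) and the 2-O-benzyl-4-O-methyl acid chloride A4 (ring C), and join the rings by two phenol acylations, each followed by a hydrogenolysis.
Weak point 1: the aromatisation by bromination and reductive debromination would put two bromine atoms on the ring only to take them off, a three-step run-up to a ring as simple as A1.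
Weak point 2: telling apart the two phenols of rings B and C would cost benzylation, methylation, saponification of a di-ortho-substituted ester in hot KOH/DMSO and chlorination on each ring, about eight operations that form no bond of the skeleton.
Weak point 3: each depside bond would come from a hindered 2,6-disubstituted aroyl chloride and would need its own debenzylation, so the line would run to some fifteen steps for three rings of the same C8 unit.

**Retrosynthetic overview**
Each benzoate ring is cut at C1–C2 and C5–C6: a but-2-ynoate ester supplies C1, C6, the C6 methyl group and the ester carbonyl, and a 1,1,3-trioxygenated buta-1,3-diene supplies C2–C5 with the oxygen pattern of that ring (Diels–Alder cycloaddition–aromatisation).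
Rings form in the order A, B, C, each grown on the C4 oxygen of the ring before it: A from a 1-methoxy-1,3-bis(silyloxy) diene (C2 OH, C4 OH), B from a 1,1-dimethoxy-3-silyloxy diene (C2 OMe, C4 OH left free for the next ester), C from a 1,3-dimethoxy-1-silyloxy diene (C2 OH, C4 OMe).
The depside carbonyls thus enter as but-2-ynoic acid, never as a hindered benzoic acid: no halogen is put on and removed, no benzyl ether, saponification or acid chloride is needed, and the only masking is a silyl ether made and removed inside the cycloaddition flask.

Key step: step 5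

Assumption: 1-methoxy-1,3-bis(trimethylsilyloxy)buta-1,3-diene, 1,1-dimethoxyethene, but-2-ynoic acid and methyl (E)-3-methoxybut-2-enoate are taken as catalogue chemicals; the C1=C2 geometry of the silyl ketene acetal dienes 2 and 16 is not controlled and is lost on aromatisation.

Step 1
Reactants: 1 methyl but-2-ynoate; 2 1-methoxy-1,3-bis(trimethylsilyloxy)buta-1,3-diene (Chan's diene)
Product: 4 methyl 2,4-dihydroxy-6-methylbenzoate (methyl orsellinate), via cyclohexadiene ketal cycloadduct 3 (not isolated)
Conditions: 2 (1.5 equiv), toluene, 115 °C (sealed tube), 24 h; then 1 M HCl, THF, 0 °C to rt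
Reagents that add atoms: none
Why: Diels–Alder cycloaddition–aromatisation in which the unsubstituted diene terminus bonds to the methyl-bearing β-carbon of the ynoate and the acetal carbon to the α-carbon, after which the mixed ketal of racemic 3 should lose methanol (the less basic silyl ether oxygen stays and is then hydrolysed), giving the 2,4-dihydroxy-6-methyl pattern of ring A and erasing the one stereocentre.

Step 2
Reactants: 4 methyl 2,4-dihydroxy-6-methylbenzoate; 5 but-2-ynoic acid
Product: 6 methyl 4-(but-2-ynoyloxy)-2-hydroxy-6-methylbenzoate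
Conditions: 5 (1.1 equiv), N,N'-dicyclohexylcarbodiimide (DCC, 1.15 equiv), DMAP (5 mol%), CH2Cl2, 0 °C, 2 h
Reagents that add atoms: none
Why: Steglich esterification should take place only at the C4 hydroxyl, because the C2 hydroxyl is hydrogen-bonded to and flanked by the ester, and the low temperature and small amount of DMAP keep the ynoate from conjugate addition.

Step 3
Reactants: 7 1,1-dimethoxyethene; 8 acetyl chloride
Product: 9 4,4-dimethoxybut-3-en-2-one
Conditions: 7 (2.2 equiv), Et2O, 0 °C to rt; distil
Reagents that add atoms: none
Why: C-acylation of the ketene acetal at its nucleophilic CH2 carbon and loss of a proton give the push–pull enone, while the second equivalent of 7 takes up the HCl as methyl acetate and chloromethane.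

Step 4
Reactants: 9 4,4-dimethoxybut-3-en-2-one
Product: 10 1,1-dimethoxy-3-(trimethylsilyloxy)buta-1,3-diene
Conditions: Me3SiCl (1.3 equiv), Et3N (1.5 equiv), ZnCl2 (3 mol%), toluene, 40 °C; filter, distil
Reagents that add atoms: chlorotrimethylsilane, C[Si](C)(C)Cl
Why: Silyl enol ether formation at the only enolisable position, the methyl ketone, under the amine/ZnCl2 conditions used for 2-silyloxy dienes gives the cross-conjugated diene.

Step 5
Reactants: 6 methyl 4-(but-2-ynoyloxy)-2-hydroxy-6-methylbenzoate; 10 1,1-dimethoxy-3-(trimethylsilyloxy)buta-1,3-diene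
Product: 13 methyl 2-hydroxy-4-[(4-hydroxy-2-methoxy-6-methylbenzoyl)oxy]-6-methylbenzoate, via ring A trimethylsilyl ether 11 (not isolated), via dimethyl ketal cycloadduct 12 (not isolated)
Conditions: N,O-bis(trimethylsilyl)acetamide (BSA, 1.2 equiv), toluene, 60 °C, 1 h; then 10 (2.5 equiv), 110 °C, 24 h; then 1 M HCl, THF, 0 °C to rt
Reagents that add atoms: none
Why: The electron-rich ketene acetal diene 10 and the aryl ynoate 11 should combine in a normal-demand, asynchronous [4+2] cycloaddition (limiting form: Mukaiyama–Michael addition, then closure onto the oxocarbenium ion) that forms the C5–C6 and C1–C2 bonds of ring B and gives the 1,4-cyclohexadiene ketal 12. The closest known reaction type is the cycloaddition–aromatisation of 1,1-dialkoxy-3-silyloxybutadienes with β-alkyl acetylenic esters, which gives 6-alkyl-4-hydroxy-2-methoxybenzoates. Ring B closes as a six-membered carbocycle by intermolecular [4+2] closure and aromatises on acid work-up: the C2 ketal ionises with loss of methanol to a 2-methoxy arenium ion that loses a proton from the C5 methylene, and the silyl ethers are hydrolysed. Regiochemistry is set by polarity, since the unsubstituted diene terminus (largest HOMO coefficient) bonds to the methyl-bearing β-carbon and the ketene acetal carbon to the α-carbon, so only the 2-methoxy-4-hydroxy-6-methyl pattern can arise. The step needs reaction at the alkyne alone: the ester carbonyls are inert to a silyl ketene acetal without a Lewis acid, and the one protic group, the chelated ring A C2 hydroxyl, is masked in the flask by BSA and freed by the same work-up. No stereocentre is formed.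

Step 6
Reactants: 13 methyl 2-hydroxy-4-[(4-hydroxy-2-methoxy-6-methylbenzoyl)oxy]-6-methylbenzoate; 5 but-2-ynoic acid
Product: 14 methyl 4-{[4-(but-2-ynoyloxy)-2-methoxy-6-methylbenzoyl]oxy}-2-hydroxy-6-methylbenzoate
Conditions: 5 (1.1 equiv), DCC (1.15 equiv), DMAP (5 mol%), CH2Cl2, 0 °C, 2 h
Reagents that add atoms: none
Why: Steglich esterification at the only non-chelated phenol, the ring B C4 hydroxyl that the diene delivered free, while the ring A C2 hydroxyl stays hydrogen-bonded to its ester and the existing aryl ester is untouched under these neutral conditions.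

Step 7
Reactants: 15 methyl (E)-3-methoxybut-2-enoate
Product: 16 1,3-dimethoxy-1-(trimethylsilyloxy)buta-1,3-diene (Brassard's diene)
Conditions: LiN(iPr)2 (1.1 equiv), THF, −78 °C; Me3SiCl (1.2 equiv), −78 °C to rt; filter, distil
Reagents that add atoms: chlorotrimethylsilane, C[Si](C)(C)Cl
Why: γ-Deprotonation of the β-methoxy enoate gives the extended ester enolate, which is O-silylated to the vinylketene acetal.

Step 8
Reactants: 14 methyl 4-{[4-(but-2-ynoyloxy)-2-methoxy-6-methylbenzoyl]oxy}-2-hydroxy-6-methylbenzoate; 16 1,3-dimethoxy-1-(trimethylsilyloxy)buta-1,3-diene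
Product: 19 methyl 2-hydroxy-4-({4-[(2-hydroxy-4-methoxy-6-methylbenzoyl)oxy]-2-methoxy-6-methylbenzoyl}oxy)-6-methylbenzoate (target), via ring A trimethylsilyl ether 17 (not isolated), via mixed ketal cycloadduct 18 (not isolated)
Conditions: BSA (1.2 equiv), toluene, 60 °C, 1 h; then 16 (2.5 equiv), 110 °C, 24 h; then 1 M HCl, THF, 0 °C to rt
Reagents that add atoms: none
Why: Diels–Alder cycloaddition–aromatisation with the same polarity-controlled regiochemistry as in step 5, in which the mixed methyl silyl ketal of racemic 18 should lose methanol and then its silyl group, so that C2 of ring C ends as a free hydroxyl while C4 keeps the methyl ether it carried in the diene; both depside esters are inert and the stereocentre of 18 is erased.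

**Compound list**
1 | methyl but-2-ynoate | CC#CC(=O)OC | starting material
2 | 1-methoxy-1,3-bis(trimethylsilyloxy)buta-1,3-diene (Chan's diene; mixture of C1=C2 isomers) | COC(O[Si](C)(C)C)=CC(=C)O[Si](C)(C)C | starting material
3 | methyl 6-methoxy-2-methyl-4,6-bis(trimethylsilyloxy)cyclohexa-1,4-diene-1-carboxylate (racemic) | COC(=O)C1=C(C)CC(O[Si](C)(C)C)=CC1(OC)O[Si](C)(C)C | intermediate (not isolated)
4 | methyl 2,4-dihydroxy-6-methylbenzoate (methyl orsellinate) | COC(=O)c1c(C)cc(O)cc1O | intermediate
5 | but-2-ynoic acid | CC#CC(=O)O | starting material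
6 | methyl 4-(but-2-ynoyloxy)-2-hydroxy-6-methylbenzoate | COC(=O)c1c(C)cc(OC(=O)C#CC)cc1O | intermediate
7 | 1,1-dimethoxyethene | COC(=C)OC | starting material
8 | acetyl chloride | CC(=O)Cl | starting material
9 | 4,4-dimethoxybut-3-en-2-one | CC(=O)C=C(OC)OC | intermediate
10 | 1,1-dimethoxy-3-(trimethylsilyloxy)buta-1,3-diene | COC(OC)=CC(=C)O[Si](C)(C)C | intermediate
11 | methyl 4-(but-2-ynoyloxy)-2-methyl-6-(trimethylsilyloxy)benzoate | COC(=O)c1c(C)cc(OC(=O)C#CC)cc1O[Si](C)(C)C | intermediate (not isolated)
12 | methyl 4-{[6,6-dimethoxy-2-methyl-4-(trimethylsilyloxy)cyclohexa-1,4-diene-1-carbonyl]oxy}-2-methyl-6-(trimethylsilyloxy)benzoate | COC(=O)c1c(C)cc(OC(=O)C2=C(C)CC(O[Si](C)(C)C)=CC2(OC)OC)cc1O[Si](C)(C)C | intermediate (not isolated)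
13 | methyl 2-hydroxy-4-[(4-hydroxy-2-methoxy-6-methylbenzoyl)oxy]-6-methylbenzoate | COC(=O)c1c(C)cc(OC(=O)c2c(C)cc(O)cc2OC)cc1O | intermediate
14 | methyl 4-{[4-(but-2-ynoyloxy)-2-methoxy-6-methylbenzoyl]oxy}-2-hydroxy-6-methylbenzoate | COC(=O)c1c(C)cc(OC(=O)c2c(C)cc(OC(=O)C#CC)cc2OC)cc1O | intermediate
15 | methyl (E)-3-methoxybut-2-enoate | CO/C(C)=C/C(=O)OC | starting material
16 | 1,3-dimethoxy-1-(trimethylsilyloxy)buta-1,3-diene (Brassard's diene; mixture of C1=C2 isomers) | COC(=C)C=C(OC)O[Si](C)(C)C | intermediate
17 | methyl 4-{[4-(but-2-ynoyloxy)-2-methoxy-6-methylbenzoyl]oxy}-2-methyl-6-(trimethylsilyloxy)benzoate | COC(=O)c1c(C)cc(OC(=O)c2c(C)cc(OC(=O)C#CC)cc2OC)cc1O[Si](C)(C)C | intermediate (not isolated)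
18 | methyl 4-[(4-{[4,6-dimethoxy-2-methyl-6-(trimethylsilyloxy)cyclohexa-1,4-diene-1-carbonyl]oxy}-2-methoxy-6-methylbenzoyl)oxy]-2-methyl-6-(trimethylsilyloxy)benzoate (racemic) | COC(=O)c1c(C)cc(OC(=O)c2c(C)cc(OC(=O)C3=C(C)CC(OC)=CC3(OC)O[Si](C)(C)C)cc2OC)cc1O[Si](C)(C)C | intermediate (not isolated)
19 | methyl 2-hydroxy-4-({4-[(2-hydroxy-4-methoxy-6-methylbenzoyl)oxy]-2-methoxy-6-methylbenzoyl}oxy)-6-methylbenzoate | COC(=O)c1c(C)cc(OC(=O)c2c(C)cc(OC(=O)c3c(C)cc(OC)cc3O)cc2OC)cc1O | target

Total step count: 8. Longest linear sequence: 5 (steps 1, 2, 5, 6, 8).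

**Steps most likely to fail**

Step 5: the β-methyl ynoate may take up the diene too slowly at a temperature the ketene acetal tolerates, so that the diene is lost to silyl transfer and oligomerisation before the ring closes. The fallback changes the two-carbon partner to an allene. It sets out from 4, which would be esterified at the C4 hydroxyl with buta-2,3-dienoic acid F1 (DCC, CH2Cl2, 0 °C) to methyl 4-(buta-2,3-dienoyloxy)-2-hydroxy-6-methylbenzoate F2. The activated C2=C3 bond of the allenic ester should add diene 10 (3 equiv, CH2Cl2, rt, chelated phenol left free) with the same orientation, to give the racemic adduct methyl 4-{[2,2-dimethoxy-6-methylidene-4-(trimethylsilyloxy)cyclohex-3-ene-1-carbonyl]oxy}-2-hydroxy-6-methylbenzoate F3. Acid work-up (loss of methanol and of the silyl group, shift of the exocyclic double bond into the ring) would bring the route back at 13.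

Step 8: on aromatisation the mixed methyl silyl ketal may partition, loss of silanol in place of methanol leaving a methyl ether at C2 of ring C, or the C4 enol ether may hydrolyse before the ring becomes aromatic; the cycloaddition may also be slower on the larger ynoate. The fallback gives up the ring construction for ring C and sets out from 13. Its only non-chelated phenol would be acylated with everninic acid F4 (2-hydroxy-4-methoxy-6-methylbenzoic acid; DCC, toluene, rt), whose own C2 hydroxyl is hydrogen-bonded to the carboxyl group and needs no protection. This comes back to the route at 19 and leaves out 14.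

Step 1: the methyl ynoate is the least activated dienophile of the three, so the cycloaddition may stall, and the same ketal partition may give the 2-O-methyl ether. The fallback sets out from orsellinic acid F5 (2,4-dihydroxy-6-methylbenzoic acid), which would be esterified at the carboxylate only (KHCO3, MeI, DMF, rt, no heating, to avoid decarboxylation), and comes back to the route at 4.

**Further compounds**
F1 | step 5 | buta-2,3-dienoic acid | C=C=CC(=O)O
F2 | step 5 | methyl 4-(buta-2,3-dienoyloxy)-2-hydroxy-6-methylbenzoate | COC(=O)c1c(C)cc(OC(=O)C=C=C)cc1O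
F3 | step 5 | methyl 4-{[2,2-dimethoxy-6-methylidene-4-(trimethylsilyloxy)cyclohex-3-ene-1-carbonyl]oxy}-2-hydroxy-6-methylbenzoate (racemic) | COC(=O)c1c(C)cc(OC(=O)C2C(=C)CC(O[Si](C)(C)C)=CC2(OC)OC)cc1O
F4 | step 8 | 2-hydroxy-4-methoxy-6-methylbenzoic acid (everninic acid) | COc1cc(C)c(C(=O)O)c(O)c1
F5 | step 1 | 2,4-dihydroxy-6-methylbenzoic acid (orsellinic acid) | Cc1cc(O)cc(O)c1C(=O)O
A1 | direct plan | methyl 2,4-dihydroxy-6-methylbenzoate (methyl orsellinate) | COC(=O)c1c(C)cc(O)cc1O
A2 | direct plan | methyl 3,5-dibromo-2,4-dihydroxy-6-methylbenzoate | COC(=O)c1c(C)c(Br)c(O)c(Br)c1O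
A3 | direct plan | 4-(benzyloxy)-2-methoxy-6-methylbenzoyl chloride | COc1cc(OCc2ccccc2)cc(C)c1C(=O)Cl
A4 | direct plan | 2-(benzyloxy)-4-methoxy-6-methylbenzoyl chloride | COc1cc(C)c(C(=O)Cl)c(OCc2ccccc2)c1
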